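## Retrosynthetic overview
1. Numbering: C1(Et)=C2–C3(Me)–C3a–C4(Me)=C5–C6(Me, dienyl)–C7(Me, CO2H)–C7a. The biomimetic IMDA (C3a–C7a and C6–C7 together) is deliberately not used.
2. The six-membered ring is formed last. It is opened at C4=C5, giving seco-acid 20, which closes by relay ring-closing metathesis.
3. Key step: the C6–C7 bond between the two quaternary carbons comes from a fragment-uniting Ireland–Claisen rearrangement of ester 19. A traceless (S)-carbinol supplies the chirality, and its pentenyl chain later serves as the metathesis relay.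
4. Acid 9 carries the five-membered ring, taken from the chiral pool. C3a, C7a and C3 are set by three successive anti additions on (R)-4-silyloxycyclopentenone, and the ketone becomes C1(Et)=C2 through an enol triflate.
5. Alcohol 18 comes from an ynone by Noyori transfer hydrogenation, directed trans-hydroalumination/iodination and Suzuki coupling with a dienylboronate.

Assumption: compounds 5–9 and 19 are carried as roughly 1:1 epimers at the propanoate α-carbon (future C7). This centre is erased on enolisation in step 13.

## Route

**Step 1**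
Reactants: 1 (4R)-4-(tert-butyldimethylsilyloxy)cyclopent-2-en-1-one; 2 isopropenylmagnesium bromide
Product: 3, the (1R,2S)-enol silane, with isopropenyl trans to OTBS and OTMS on the former carbonyl carbon
Conditions: 2, CuBr·SMe2 (10 mol %), TMSCl, DMPU, THF, −78 °C
Reagents that add atoms: isopropenylmagnesium bromide CC(=C)[Mg]Br; chlorotrimethylsilane C[Si](C)(C)Cl
Why: TMSCl-accelerated Cu-catalysed 1,4-addition (prostaglandin type) brings the nucleophile in anti to the silyloxy group, which sets C3a, and in-situ silylation fixes the enolate at the future C7a.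

**Step 2**
Reactants: 3; 4 methyl 2-bromopropanoate (racemic)
Product: 5, the all-trans keto ester methyl 2-[(1S,2S,3R)-3-(TBSO)-5-oxo-2-(prop-1-en-2-yl)cyclopentyl]propanoate
Conditions: fac-Ir(ppy)3 (1 mol %), 2,6-lutidine, MeCN, blue LED, rt
Reagents that add atoms: methyl 2-bromopropanoate CC(Br)C(=O)OC
Why: In this photoredox radical–polar crossover α-alkylation of an enol silane, the electrophilic α-ester radical adds to the enol carbon anti to the isopropenyl group (sets C7a trans), oxidation and desilylation return the ketone, and the non-basic medium avoids β-silyloxy elimination before the C–C bond forms.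

**Step 3**
Reactants: 5
Product: 6 methyl 2-[(1S,5S)-2-oxo-5-(prop-1-en-2-yl)cyclopent-3-en-1-yl]propanoate
Conditions: DBU, CH2Cl2, 0 °C, short contact
Reagents that add atoms: none
Why: E1cB loss of silanolate (PGE-to-PGA type) unmasks a new enone, the epimerisable C7a remains in the favoured trans arrangement, and cold, brief exposure avoids γ-deprotonation at C3a.

**Step 4**
Reactants: 6
Product: 7, the enol triflate methyl 2-[(1S,4S,5S)-4-methyl-5-(prop-1-en-2-yl)-2-(triflyloxy)cyclopent-2-en-1-yl]propanoate
Conditions: Me2CuLi, Et2O/THF, −78 °C; then Comins' reagent, −78 to 0 °C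
Reagents that add atoms: lithium dimethylcuprate [Li+].C[Cu-]C; Comins' reagent O=S(=O)(C(F)(F)F)N(c1ccc(Cl)cn1)S(=O)(=O)C(F)(F)F
Why: Gilman conjugate addition anti to the adjacent isopropenyl group sets C3, and O-triflation of the regiodefined enolate places the future C1=C2 double bond unambiguously while the methyl ester is inert at −78 °C.

**Step 5**
Reactants: 7
Product: 8 methyl 2-[(1S,4R,5S)-2-ethyl-4-methyl-5-(prop-1-en-2-yl)cyclopent-2-en-1-yl]propanoate
Conditions: EtMgBr, Fe(acac)3 (5 mol %), THF/NMP, −30 °C
Reagents that add atoms: ethylmagnesium bromide CC[Mg]Br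
Why: Iron-catalysed Kumada-type alkyl–alkenyl coupling outruns ester attack and β-hydride elimination, so OTf is replaced by ethyl without touching any stereocentre.

**Step 6**
Reactants: 8
Product: 9 2-[(1S,4R,5S)-2-ethyl-4-methyl-5-(prop-1-en-2-yl)cyclopent-2-en-1-yl]propanoic acid
Conditions: LiOH, THF/MeOH/H2O, 45 °C; then aq. KHSO4
Reagents that add atoms: lithium hydroxide/water [Li+].[OH-]
Why: Ordinary BAc2 saponification affects only the inconsequential α-carbon, because none of the ring stereocentres is acidic any longer.

**Step 7**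
Reactants: 10 hex-5-enoyl chloride; 11 propyne
Product: 12 non-8-en-2-yn-4-one
Conditions: PdCl2(PPh3)2 (2 mol %), CuI (4 mol %), Et3N, THF, rt
Reagents that add atoms: propyne CC#C
Why: Acyl Sonogashira coupling gives the ynone directly and leaves the isolated terminal alkene untouched.

**Step 8**
Reactants: 12
Product: 13 (4S)-non-8-en-2-yn-4-ol
Conditions: Ru[(S,S)-TsDPEN](p-cymene) (1 mol %), i-PrOH, rt
Reagents that add atoms: none
Why: In the Noyori asymmetric transfer hydrogenation the alkyne plays the role of the aryl group, so the (S,S)-catalyst gives the (S)-propargylic alcohol and sets the controlling carbinol without reducing alkene or alkyne.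

**Step 9**
Reactants: 13
Product: 14 (2Z,4S)-2-iodonona-2,8-dien-4-ol
Conditions: Red-Al, THF, 0 °C to rt; EtOAc; then I2, −78 °C
Reagents that add atoms: iodine II
Why: Hydroxyl-directed trans-hydroalumination gives the cyclic alkenylalanate with Al on the distal carbon cis to the carbinol, and iodinolysis with retention gives the Z-iodide.

**Step 10**
Reactants: 15 (E)-cinnamaldehyde; 16 bis[(pinacolato)boryl]methane
Product: 17 2-[(1E,3E)-4-phenylbuta-1,3-dien-1-yl]-4,4,5,5-tetramethyl-1,3,2-dioxaborolane
Conditions: LiTMP, THF, 0 °C; then 15, −78 °C to rt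
Reagents that add atoms: bis[(pinacolato)boryl]methane CC1(C)OB(CB2OC(C)(C)C(C)(C)O2)OC1(C)C
Why: Boron–Wittig olefination proceeds by 1,2-addition of the α-boryl carbanion and syn B–O elimination to give the E-alkenylboronate.

**Step 11**
Reactants: 14; 17
Product: 18 (6S,7Z,9E,11E)-8-methyl-12-phenyldodeca-1,7,9,11-tetraen-6-ol
Conditions: Pd(dppf)Cl2 (5 mol %), aq. K3PO4, THF, rt, degassed, dark
Reagents that add atoms: none beyond numbered reactant 17
Why: Suzuki–Miyaura coupling retains geometry at both partners, placing the dienyl group cis to the carbinol, and it tolerates the free OH and the terminal alkene.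

**Step 12**
Reactants: 9; 18
Product: 19, the ester of 9 with 18, (S) at the carbinol
Conditions: 2,4,6-trichlorobenzoyl chloride, Et3N, toluene; then 18, DMAP, 0 °C to rt
Reagents that add atoms: none (both partners are numbered reactants)
Why: Yamaguchi esterification is an acyl transfer to oxygen, so the carbinol configuration and all alkene geometries are retained under mild, non-ionising conditions.

**Step 13 (key step)**
Reactants: 19
Product: 20 (2R,3R,4E)-2-[(1R,4R,5S)-2-ethyl-4-methyl-5-(prop-1-en-2-yl)cyclopent-2-en-1-yl]-2,3-dimethyl-3-[(1E,3E)-4-phenylbuta-1,3-dien-1-yl]deca-4,9-dienoic acid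
Conditions: LDA, TMSCl/Et3N (in-situ quench), THF, −78 °C; warm to rt, then 40 °C; aq. NH4Cl/MeOH
Reagents that add atoms: none (TMS is lost on work-up)
Why: In this Ireland–Claisen [3,3] rearrangement, LDA/THF gives the ketene acetal with the bulky cyclopentenyl group syn to the allylic oxygen and Me syn to OTMS, and the chair transition state keeps the pentenyl chain of the (S)-carbinol equatorial (an axial chain would clash with the cis-dienyl) and places cyclopentenyl and dienyl anti across the forming bond, so 1,3-chirality transfer sets C6 and C7 together in an approach matched with the C7a centre.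

**Step 14**
Reactants: 20
Product: 21 22-nor-zyggomphic acid B
Conditions: Hoveyda–Grubbs II (10 mol %), 1,4-benzoquinone (20 mol %), toluene (1 mM), 60 °C, Ar sparge
Reagents that add atoms: none (cyclopentene and ethylene are lost)
Why: In the relay ring-closing metathesis Ru loads at the only monosubstituted alkene, expels cyclopentene to place the carbene on hindered C5, and closes onto the nearby isopropenyl group to form the trans-fused trisubstituted C4=C5 ring faster than it can attack the internal phenyl-capped diene, with no stereocentre touched.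

## Compound list
| No. | Name | SMILES | Role |
|---|---|---|---|
| 1 | (4R)-4-(tert-butyldimethylsilyloxy)cyclopent-2-en-1-one | O=C1C=C[C@H](O[Si](C)(C)C(C)(C)C)C1 | starting material |
| 2 | isopropenylmagnesium bromide | CC(=C)[Mg]Br | starting material |
| 3 | tert-butyl(dimethyl){[(1R,2S)-2-(prop-1-en-2-yl)-4-(trimethylsilyloxy)cyclopent-3-en-1-yl]oxy}silane | C[Si](C)(C)OC1=C[C@@H](C(C)=C)[C@H](O[Si](C)(C)C(C)(C)C)C1 | intermediate |
| 4 | methyl 2-bromopropanoate | CC(Br)C(=O)OC | starting material |
| 5 | methyl 2-[(1S,2S,3R)-3-(TBSO)-5-oxo-2-(prop-1-en-2-yl)cyclopentyl]propanoate | O=C1C[C@@H](O[Si](C)(C)C(C)(C)C)[C@H](C(C)=C)[C@H]1C(C)C(=O)OC | intermediate |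
| 6 | methyl 2-[(1S,5S)-2-oxo-5-(prop-1-en-2-yl)cyclopent-3-en-1-yl]propanoate | O=C1C=C[C@H](C(C)=C)[C@H]1C(C)C(=O)OC | intermediate |
| 7 | methyl 2-[(1S,4S,5S)-4-methyl-5-(prop-1-en-2-yl)-2-(triflyloxy)cyclopent-2-en-1-yl]propanoate | FC(F)(F)S(=O)(=O)OC1=C[C@@H](C)[C@H](C(C)=C)[C@H]1C(C)C(=O)OC | intermediate |
| 8 | methyl 2-[(1S,4R,5S)-2-ethyl-4-methyl-5-(prop-1-en-2-yl)cyclopent-2-en-1-yl]propanoate | CCC1=C[C@@H](C)[C@H](C(C)=C)[C@H]1C(C)C(=O)OC | intermediate |
| 9 | 2-[(1S,4R,5S)-2-ethyl-4-methyl-5-(prop-1-en-2-yl)cyclopent-2-en-1-yl]propanoic acid | CCC1=C[C@@H](C)[C@H](C(C)=C)[C@H]1C(C)C(=O)O | intermediate |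
| 10 | hex-5-enoyl chloride | C=CCCCC(=O)Cl | starting material |
| 11 | propyne | CC#C | starting material |
| 12 | non-8-en-2-yn-4-one | CC#CC(=O)CCCC=C | intermediate |
| 13 | (4S)-non-8-en-2-yn-4-ol | C=CCCC[C@H](O)C#CC | intermediate |
| 14 | (2Z,4S)-2-iodonona-2,8-dien-4-ol | C=CCCC[C@H](O)/C=C(/C)I | intermediate |
| 15 | (E)-cinnamaldehyde | O=C/C=C/c1ccccc1 | starting material |
| 16 | bis[(pinacolato)boryl]methane | CC1(C)OB(CB2OC(C)(C)C(C)(C)O2)OC1(C)C | starting material |
| 17 | (1E,3E)-4-phenylbuta-1,3-dienylboronic acid pinacol ester | CC1(C)OB(/C=C/C=C/c2ccccc2)OC1(C)C | intermediate |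
| 18 | (6S,7Z,9E,11E)-8-methyl-12-phenyldodeca-1,7,9,11-tetraen-6-ol | C=CCCC[C@H](O)/C=C(/C)\C=C\C=C\c1ccccc1 | intermediate |
| 19 | (6S,7Z,9E,11E)-8-methyl-12-phenyldodeca-1,7,9,11-tetraen-6-yl 2-[(1S,4R,5S)-2-ethyl-4-methyl-5-(prop-1-en-2-yl)cyclopent-2-en-1-yl]propanoate | CCC1=C[C@@H](C)[C@H](C(C)=C)[C@H]1C(C)C(=O)O[C@@H](CCCC=C)/C=C(/C)\C=C\C=C\c1ccccc1 | intermediate |
| 20 | seco-acid (full name in step 13) | CCC1=C[C@@H](C)[C@H](C(C)=C)[C@H]1[C@@](C)(C(=O)O)[C@@](C)(/C=C/C=C/c1ccccc1)/C=C/CCCC=C | intermediate |
| 21 | 22-nor-zyggomphic acid B, (3R,3aS,6S,7R,7aR)-1-ethyl-3,4,6,7-tetramethyl-6-[(1E,3E)-4-phenylbuta-1,3-dienyl]-3a,6,7,7a-tetrahydro-3H-indene-7-carboxylic acid | CCC1=C[C@@H](C)[C@@H]2C(C)=C[C@](C)(/C=C/C=C/c3ccccc3)[C@](C)(C(=O)O)[C@@H]12 | target |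

## Totals
The route has 14 steps in total. The longest linear sequence is 9 steps (steps 1–6, then 12–14).

## Three steps most likely to fail
1. **Step 13 (Ireland–Claisen).**
   - Failure modes: imperfect E/Z control of the tetrasubstituted ketene acetal or leakage through a boat transition state would erode C7, and base-induced 1,4-elimination of the trienyl carboxylate could compete. C6 depends only on the carbinol and the alkene face, so it is secure.
   - Fallback: remove the methyl group from the rearrangement. Use methyl bromoacetate in step 2 so that the Claisen runs through a trisubstituted ketene acetal of reliable geometry, and close the ring as in step 14. Then install the C7 methyl last by alkylating the bicyclic carboxylate dianion (LDA, MeI) on the face anti to the pseudo-axial dienyl group at C6.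
2. **Step 14 (relay RCM next to a polyene).**
   - Failure modes: slow closure beside two quaternary carbons could allow Ru to cleave the phenyldiene.
   - Fallback: postpone the polyene. Couple 14 with (E)-3-(TBSO)prop-1-enyl-Bpin in step 11, then carry out the Claisen and RCM on the substrate that lacks the diene. Finish with TBAF, MnO2 and an E-selective HWE reaction with diethyl benzylphosphonate, carried out on the carboxylate salt.
3. **Steps 2 and 3 (C7a–C7 bond next to a β-silyloxy ketone).**
   - Failure modes: low radical chemoselectivity against the isopropenyl group, or scrambling during the elimination.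
   - Fallback: make the C7a–C7 bond by a sigmatropic route instead.
     - Start from the (S)-enantiomer of 1 and carry out isopropenyl cuprate addition with MeI trapping, DBU elimination, α-iodination, Negishi ethylation and Luche reduction. This gives 2-ethyl-4-isopropenyl-5-methylcyclopent-2-enol.
     - Treat this alcohol with triethyl orthopropionate in a Johnson–Claisen rearrangement. It delivers C7 suprafacially to C7a and creates C1=C2 in the same step, converging on the ethyl ester analogue of 8.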